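## Retrosynthetic overview

1. The last C–C bond made is the one from C4' of the 4-arylisoflavan unit (rings A', C', B') to ring E, the aryl ring it shares with the 3-arylchroman unit (rings A, C). It comes from Friedel–Crafts opening of pterocarpan 22 by isoflavan 12, followed by removal of two sulfonates and one silyl ether.
2. Isoflavan 12 comes from 3-aryl-2H-chromene 11 by asymmetric hydrogenation; 11 comes from stilbene acylal 8 by closing ring C at C2–C3.
3. Enabling feature: in 8, O1 on ring A stands ortho to the (E)-styryl group, so after ionisation C2=O1(+), the ring A bond C8a–C4a and the alkene C4=C3 form a cis-fixed 2-oxahexatriene. Closure at C2–C3 puts the charge on C4, where O1 stabilises it; the 3,5-dioxygenated ring E cannot stabilise charge on C3.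
4. Acylal 8 is built by Wittig olefination (phosphonium salt 4 + aldehyde 6) and O-acyloxymethylation. Pterocarpan 22 is built by chalcone formation, oxidative aryl migration to the isoflavone, transfer hydrogenation with dynamic kinetic resolution, and acid closure.
5. Ring order: ring C (step 7); ring C' as a pyranone (step 10); the dihydrofuran ring of 22 as a temporary ring (step 13), opened again in step 14.

Key step: step 7

Assumption: the SMILES is read as (3R) in the 3-arylchroman unit and (3'R,4'S), 3',4'-trans, in the 4-arylisoflavan unit; rotation about the C4'–ring E bond is taken as free, since no axis is defined.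

## Route

Step 1
Reactants: 1 2,4-dihydroxybenzaldehyde
Product: 2 4-formyl-3-hydroxyphenyl 4-methylbenzenesulfonate
Conditions: TsCl (1.05 equiv), K2CO3, acetone, 0 °C to rt
Reagents that add atoms: p-toluenesulfonyl chloride, Cc1ccc(cc1)S(=O)(=O)Cl
Why: Selective O-sulfonylation: the 2-OH is locked in a hydrogen bond to the formyl group, so the free 4-OH should react; the electron-poor sulfonate is chosen because it later keeps ring A out of the Friedel–Crafts step.

Step 2
Reactants: 2 4-formyl-3-hydroxyphenyl 4-methylbenzenesulfonate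
Product: 3 3-hydroxy-4-(hydroxymethyl)phenyl 4-methylbenzenesulfonate
Conditions: NaBH4, MeOH/THF, 0 °C
Reagents that add atoms: none
Why: Borohydride reduction of the aldehyde; the aryl sulfonate is inert to NaBH4.

Step 3
Reactants: 3 3-hydroxy-4-(hydroxymethyl)phenyl 4-methylbenzenesulfonate
Product: 4 {[2-hydroxy-4-(tosyloxy)phenyl]methyl}triphenylphosphonium bromide
Conditions: PPh3·HBr, MeCN, reflux
Reagents that add atoms: triphenylphosphine hydrobromide, [Br-].[PH+](c1ccccc1)(c1ccccc1)c1ccccc1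
Why: Phosphonium salt formation from an o-hydroxybenzyl alcohol: HBr ionises the benzylic alcohol (o-quinone methide type cation) and PPh3 captures it.

Step 4
Reactants: 5 3-hydroxy-5-methoxybenzaldehyde
Product: 6 3-methoxy-5-[(triisopropylsilyl)oxy]benzaldehyde
Conditions: i-Pr3SiCl, imidazole, DMF, rt
Reagents that add atoms: chlorotriisopropylsilane, CC(C)[Si](Cl)(C(C)C)C(C)C
Why: Silylation of the phenol (silyl chloride/imidazole); the bulky silyl ether is chosen to shield both positions ortho to it in step 14.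

Step 5
Reactants: 4 {[2-hydroxy-4-(tosyloxy)phenyl]methyl}triphenylphosphonium bromide; 6 3-methoxy-5-[(triisopropylsilyl)oxy]benzaldehyde
Product: 7 3-hydroxy-4-[(E)-2-{3-methoxy-5-[(triisopropylsilyl)oxy]phenyl}ethenyl]phenyl 4-methylbenzenesulfonate
Conditions: LiN(SiMe3)2 (2.1 equiv), THF, −78 °C to rt; then cat. PhSSPh, hν, THF (Z to E)
Reagents that add atoms: none
Why: Wittig olefination of the phenoxide ylide from 4 with aldehyde 6; thiyl-radical equilibration should converge the alkene on the E isomer, which places ring E on the outside of the triene that closes in step 7.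

Step 6
Reactants: 7 3-hydroxy-4-[(E)-2-{3-methoxy-5-[(triisopropylsilyl)oxy]phenyl}ethenyl]phenyl 4-methylbenzenesulfonate
Product: 8 {2-[(E)-2-{3-methoxy-5-[(triisopropylsilyl)oxy]phenyl}ethenyl]-5-(tosyloxy)phenoxy}methyl 2,2-dimethylpropanoate
Conditions: ClCH2OC(O)t-Bu, K2CO3, NaI (cat.), acetone, rt
Reagents that add atoms: chloromethyl pivalate, CC(C)(C)C(=O)OCCl
Why: Williamson-type O-alkylation of the only free phenol at the activated chloromethyl carbon; this brings in C2 as a latent oxocarbenium ion (acylal).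

Step 7
Reactants: 8 {2-[(E)-2-{3-methoxy-5-[(triisopropylsilyl)oxy]phenyl}ethenyl]-5-(tosyloxy)phenoxy}methyl 2,2-dimethylpropanoate
Product: 11 3-{3-methoxy-5-[(triisopropylsilyl)oxy]phenyl}-2H-chromen-7-yl 4-methylbenzenesulfonate, via aryloxymethyl oxocarbenium triflate 9 (not isolated), via chroman-4-yl cation triflate 10 (not isolated)
Conditions: Me3SiOTf (1.2 equiv), 2,6-di-tert-butyl-4-methylpyridine (1.5 equiv), CH2Cl2 (0.01 M), −78 to −20 °C
Reagents that add atoms: none
Why: Proposed new method: Silyl triflate removes pivalate from the acylal to give aryloxymethyl oxocarbenium ion 9, in which C2=O1, the ring A bond C8a–C4a and the alkene C4=C3 form a cis-fixed 2-oxahexatriene cation; thermal disrotatory 6π-electrocyclisation (formally a 6-endo-trig Prins-type attack of C3 on C2) forms the C2–C3 bond and ring C and gives cation 10, which loses H3 to the hindered pyridine to give chromene 11. The closest known reaction types are the Prins cyclisation of α-acyloxy ethers under silyl triflates, the oxa-Povarov reaction of aryl oxocarbenium ions with alkenes and the condensation of aldehydes with 2-alkenylanilines to 1,2-dihydroquinolines; what is new is the closure of a formaldehyde-level aryloxymethyl cation onto a stilbene. Ring C is the only ring closed, by the 6π/6-endo mode; 5-exo attack through C4 would put the charge on C3 beside the meta-dioxygenated ring E, where no oxygen can stabilise it, whereas charge on C4 is stabilised by O1. No stereocentre remains after the step (C3 is sp3 only in 10 and is set in step 8), and the E alkene places ring E outside and H3 inside the closing triene. The selectivity needed is ring closure over intermolecular arene alkylation and over acid-induced oligomerisation of 11; high dilution, the electron-poor sulfonate on ring A and the non-nucleophilic base that takes up the triflic acid should secure it.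

Step 8
Reactants: 11 3-{3-methoxy-5-[(triisopropylsilyl)oxy]phenyl}-2H-chromen-7-yl 4-methylbenzenesulfonate
Product: 12 (3R)-3-{3-methoxy-5-[(triisopropylsilyl)oxy]phenyl}-3,4-dihydro-2H-chromen-7-yl 4-methylbenzenesulfonate
Conditions: H2 (50 bar), [Ir(cod)((S)-tBu-PHOX)][B(C6H3(CF3)2)4] (2 mol %), CH2Cl2, rt
Reagents that add atoms: none
Why: Iridium N,P-catalysed asymmetric hydrogenation of an unfunctionalised trisubstituted aryl alkene (the reaction type used for isoflav-3-enes); the catalyst selects the alkene face and thereby sets C3 as R, the ligand antipode being assigned by analogy with (E)-α-methylstilbene.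

Step 9
Reactants: 13 1-[4-(benzyloxy)-2-hydroxyphenyl]ethanone; 14 2-(benzyloxy)-4,5-dimethoxybenzaldehyde
Product: 15 (2E)-1-[4-(benzyloxy)-2-hydroxyphenyl]-3-[2-(benzyloxy)-4,5-dimethoxyphenyl]prop-2-en-1-one
Conditions: KOH, EtOH, rt
Reagents that add atoms: none
Why: Claisen–Schmidt condensation (aldol addition and E1cB dehydration) gives the E-chalcone.

Step 10
Reactants: 15 (2E)-1-[4-(benzyloxy)-2-hydroxyphenyl]-3-[2-(benzyloxy)-4,5-dimethoxyphenyl]prop-2-en-1-one
Product: 17 7-(benzyloxy)-3-[2-(benzyloxy)-4,5-dimethoxyphenyl]-4H-chromen-4-one, via dimethyl acetal 16 (not isolated)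
Conditions: Tl(NO3)3·3H2O (1.1 equiv), MeOH/HC(OMe)3, rt; then HCl, MeOH, reflux
Reagents that add atoms: none
Why: Oxidative 1,2-aryl migration of the chalcone by trivalent thallium (the electron-rich trioxygenated ring migrates through a phenonium ion to give acetal 16), then acid-induced closure of the phenol onto the acetal carbon with loss of methanol gives the isoflavone; the sequence mirrors isoflavone biogenesis.

Step 11
Reactants: 17 7-(benzyloxy)-3-[2-(benzyloxy)-4,5-dimethoxyphenyl]-4H-chromen-4-one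
Product: 18 7-hydroxy-3-(2-hydroxy-4,5-dimethoxyphenyl)-4H-chromen-4-one
Conditions: H2 (1 atm), Pd/C, EtOAc/MeOH, rt
Reagents that add atoms: none
Why: Hydrogenolysis of both benzyl ethers over palladium; the chromone double bond is reduced much more slowly.

Step 12
Reactants: 18 7-hydroxy-3-(2-hydroxy-4,5-dimethoxyphenyl)-4H-chromen-4-one
Product: 19 3-(2-hydroxy-4,5-dimethoxyphenyl)-4-oxo-4H-chromen-7-yl 4-methylbenzenesulfonate
Conditions: TsCl (1.0 equiv), K2CO3 (1.1 equiv), acetone, 0 °C
Reagents that add atoms: p-toluenesulfonyl chloride, Cc1ccc(cc1)S(=O)(=O)Cl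
Why: Selective O-sulfonylation: the 7-OH is a vinylogous carboxylic acid and far more acidic than the ring B' hydroxyl, so one equivalent of base and TsCl should take it; the sulfonate deactivates ring A' against self-alkylation in step 14.

Step 13
Reactants: 19 3-(2-hydroxy-4,5-dimethoxyphenyl)-4-oxo-4H-chromen-7-yl 4-methylbenzenesulfonate
Product: 22 (6aR,11aR)-8,9-dimethoxy-6a,11a-dihydro-6H-[1]benzofuro[3,2-c]chromen-3-yl 4-methylbenzenesulfonate, via isoflavanone 20 (not isolated), via cis-isoflavan-4-ol 21 (not isolated)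
Conditions: RuCl(p-cymene)[(R,R)-TsDPEN] (2 mol %), HCO2H/Et3N, EtOAc, 40 °C; then conc. HCl, rt
Reagents that add atoms: none
Why: Asymmetric transfer hydrogenation (Noyori type) with dynamic kinetic resolution: conjugate reduction gives the configurationally labile isoflavanone 20, the divalent ruthenium hydride then reduces the fast-reacting enantiomer to cis-(3R,4R)-alcohol 21 (catalyst sets C4', the cis requirement sets C3'), and HCl ionises the benzylic alcohol so that the ring B' phenol closes the cis-fused dihydrofuran ring (SN1, 5-exo).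

Step 14
Reactants: 12 (3R)-3-{3-methoxy-5-[(triisopropylsilyl)oxy]phenyl}-3,4-dihydro-2H-chromen-7-yl 4-methylbenzenesulfonate; 22 (6aR,11aR)-8,9-dimethoxy-6a,11a-dihydro-6H-[1]benzofuro[3,2-c]chromen-3-yl 4-methylbenzenesulfonate
Product: 23 (3R,4S)-3-(2-hydroxy-4,5-dimethoxyphenyl)-4-{2-methoxy-6-[(3R)-7-(tosyloxy)-3,4-dihydro-2H-chromen-3-yl]-4-[(triisopropylsilyl)oxy]phenyl}-3,4-dihydro-2H-chromen-7-yl 4-methylbenzenesulfonate
Conditions: BF3·OEt2 (1.5 equiv), CH2Cl2, −40 to 0 °C, slow addition of 22 to 12 (1.3 equiv)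
Reagents that add atoms: none
Why: Lewis acid opening of the benzylic C–O bond of the pterocarpan gives the O1'-stabilised isoflavan-4-yl cation, which ring E of 12 should attack in a Friedel–Crafts alkylation (the known way from pterocarpans to 4-arylisoflavans) at the one carbon that is para to the silyloxy group, ortho to methoxy and not flanked by the bulky silyl ether; attack anti to the C3' aryl group sets C4' as S (3',4'-trans), while both sulfonates keep rings A and A' from competing and reclosure to 22 keeps the cation concentration low.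

Step 15
Reactants: 23 (3R,4S)-3-(2-hydroxy-4,5-dimethoxyphenyl)-4-{2-methoxy-6-[(3R)-7-(tosyloxy)-3,4-dihydro-2H-chromen-3-yl]-4-[(triisopropylsilyl)oxy]phenyl}-3,4-dihydro-2H-chromen-7-yl 4-methylbenzenesulfonate
Product: 24 (3R,4S)-4-{4-hydroxy-2-[(3R)-7-hydroxy-3,4-dihydro-2H-chromen-3-yl]-6-methoxyphenyl}-3-(2-hydroxy-4,5-dimethoxyphenyl)-3,4-dihydro-2H-chromen-7-ol
Conditions: KOH, degassed MeOH/THF/H2O, 60 °C, Ar; then aq. NH4Cl
Reagents that add atoms: none
Why: Alkaline cleavage of both aryl sulfonates (hydroxide at sulfur) and of the aryl silyl ether (hydroxide at silicon) in one operation; no stereocentre is acidic enough to epimerise under these conditions.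

## Compound list

1 | 2,4-dihydroxybenzaldehyde | O=Cc1ccc(O)cc1O | starting material
2 | 4-formyl-3-hydroxyphenyl 4-methylbenzenesulfonate | Cc1ccc(cc1)S(=O)(=O)Oc1ccc(C=O)c(O)c1 | intermediate
3 | 3-hydroxy-4-(hydroxymethyl)phenyl 4-methylbenzenesulfonate | Cc1ccc(cc1)S(=O)(=O)Oc1ccc(CO)c(O)c1 | intermediate
4 | {[2-hydroxy-4-(tosyloxy)phenyl]methyl}triphenylphosphonium bromide | [Br-].Cc1ccc(cc1)S(=O)(=O)Oc1ccc(C[P+](c2ccccc2)(c2ccccc2)c2ccccc2)c(O)c1 | intermediate
5 | 3-hydroxy-5-methoxybenzaldehyde | COc1cc(O)cc(C=O)c1 | starting material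
6 | 3-methoxy-5-[(triisopropylsilyl)oxy]benzaldehyde | COc1cc(O[Si](C(C)C)(C(C)C)C(C)C)cc(C=O)c1 | intermediate
7 | 3-hydroxy-4-[(E)-2-{3-methoxy-5-[(triisopropylsilyl)oxy]phenyl}ethenyl]phenyl 4-methylbenzenesulfonate | Cc1ccc(cc1)S(=O)(=O)Oc1ccc(/C=C/c2cc(OC)cc(O[Si](C(C)C)(C(C)C)C(C)C)c2)c(O)c1 | intermediate
8 | {2-[(E)-2-{3-methoxy-5-[(triisopropylsilyl)oxy]phenyl}ethenyl]-5-(tosyloxy)phenoxy}methyl 2,2-dimethylpropanoate | Cc1ccc(cc1)S(=O)(=O)Oc1ccc(/C=C/c2cc(OC)cc(O[Si](C(C)C)(C(C)C)C(C)C)c2)c(OCOC(=O)C(C)(C)C)c1 | intermediate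
9 | methylidene{2-[(E)-2-{3-methoxy-5-[(triisopropylsilyl)oxy]phenyl}ethenyl]-5-(tosyloxy)phenyl}oxonium triflate (not isolated) | C=[O+]c1cc(OS(=O)(=O)c2ccc(C)cc2)ccc1/C=C/c1cc(OC)cc(O[Si](C(C)C)(C(C)C)C(C)C)c1.[O-]S(=O)(=O)C(F)(F)F | intermediate
10 | 3-{3-methoxy-5-[(triisopropylsilyl)oxy]phenyl}-7-(tosyloxy)-3,4-dihydro-2H-chromen-4-ylium triflate, racemic at C3 (not isolated) | Cc1ccc(cc1)S(=O)(=O)Oc1ccc2[CH+]C(COc2c1)c1cc(OC)cc(O[Si](C(C)C)(C(C)C)C(C)C)c1.[O-]S(=O)(=O)C(F)(F)F | intermediate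
11 | 3-{3-methoxy-5-[(triisopropylsilyl)oxy]phenyl}-2H-chromen-7-yl 4-methylbenzenesulfonate | Cc1ccc(cc1)S(=O)(=O)Oc1ccc2C=C(COc2c1)c1cc(OC)cc(O[Si](C(C)C)(C(C)C)C(C)C)c1 | intermediate
12 | (3R)-3-{3-methoxy-5-[(triisopropylsilyl)oxy]phenyl}-3,4-dihydro-2H-chromen-7-yl 4-methylbenzenesulfonate | COc1cc(O[Si](C(C)C)(C(C)C)C(C)C)cc(c1)[C@@H]1COc2cc(OS(=O)(=O)c3ccc(C)cc3)ccc2C1 | intermediate
13 | 1-[4-(benzyloxy)-2-hydroxyphenyl]ethanone | CC(=O)c1ccc(OCc2ccccc2)cc1O | starting material
14 | 2-(benzyloxy)-4,5-dimethoxybenzaldehyde | COc1cc(C=O)c(OCc2ccccc2)cc1OC | starting material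
15 | (2E)-1-[4-(benzyloxy)-2-hydroxyphenyl]-3-[2-(benzyloxy)-4,5-dimethoxyphenyl]prop-2-en-1-one | COc1cc(/C=C/C(=O)c2ccc(OCc3ccccc3)cc2O)c(OCc2ccccc2)cc1OC | intermediate
16 | 1-[4-(benzyloxy)-2-hydroxyphenyl]-2-[2-(benzyloxy)-4,5-dimethoxyphenyl]-3,3-dimethoxypropan-1-one, racemic (not isolated) | COc1cc(C(C(OC)OC)C(=O)c2ccc(OCc3ccccc3)cc2O)c(OCc2ccccc2)cc1OC | intermediate
17 | 7-(benzyloxy)-3-[2-(benzyloxy)-4,5-dimethoxyphenyl]-4H-chromen-4-one | COc1cc(c(OCc2ccccc2)cc1OC)-c1coc2cc(OCc3ccccc3)ccc2c1=O | intermediate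
18 | 7-hydroxy-3-(2-hydroxy-4,5-dimethoxyphenyl)-4H-chromen-4-one | COc1cc(c(O)cc1OC)-c1coc2cc(O)ccc2c1=O | intermediate
19 | 3-(2-hydroxy-4,5-dimethoxyphenyl)-4-oxo-4H-chromen-7-yl 4-methylbenzenesulfonate | COc1cc(c(O)cc1OC)-c1coc2cc(OS(=O)(=O)c3ccc(C)cc3)ccc2c1=O | intermediate
20 | 3-(2-hydroxy-4,5-dimethoxyphenyl)-4-oxo-3,4-dihydro-2H-chromen-7-yl 4-methylbenzenesulfonate, C3 configurationally labile (not isolated) | COc1cc(O)c(cc1OC)C1COc2cc(OS(=O)(=O)c3ccc(C)cc3)ccc2C1=O | intermediate
21 | (3R,4R)-4-hydroxy-3-(2-hydroxy-4,5-dimethoxyphenyl)-3,4-dihydro-2H-chromen-7-yl 4-methylbenzenesulfonate, 3,4-cis (not isolated) | COc1cc(O)c([C@@H]2COc3cc(OS(=O)(=O)c4ccc(C)cc4)ccc3[C@@H]2O)cc1OC | intermediate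
22 | (6aR,11aR)-8,9-dimethoxy-6a,11a-dihydro-6H-[1]benzofuro[3,2-c]chromen-3-yl 4-methylbenzenesulfonate | COc1cc2c(cc1OC)[C@@H]1COc3cc(OS(=O)(=O)c4ccc(C)cc4)ccc3[C@@H]1O2 | intermediate
23 | (3R,4S)-3-(2-hydroxy-4,5-dimethoxyphenyl)-4-{2-methoxy-6-[(3R)-7-(tosyloxy)-3,4-dihydro-2H-chromen-3-yl]-4-[(triisopropylsilyl)oxy]phenyl}-3,4-dihydro-2H-chromen-7-yl 4-methylbenzenesulfonate | COc1cc(O)c([C@@H]2COc3cc(OS(=O)(=O)c4ccc(C)cc4)ccc3[C@H]2c2c(OC)cc(O[Si](C(C)C)(C(C)C)C(C)C)cc2[C@@H]2COc3cc(OS(=O)(=O)c4ccc(C)cc4)ccc3C2)cc1OC | intermediate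
24 | (3R,4S)-4-{4-hydroxy-2-[(3R)-7-hydroxy-3,4-dihydro-2H-chromen-3-yl]-6-methoxyphenyl}-3-(2-hydroxy-4,5-dimethoxyphenyl)-3,4-dihydro-2H-chromen-7-ol (CNP0266829.1) | COc1cc(O)c([C@@H]2COc3cc(O)ccc3[C@H]2c2c(OC)cc(O)cc2[C@@H]2COc3cc(O)ccc3C2)cc1OC | target

## Step count and risks

Total step count: 15.
Longest linear sequence: 9 steps (1, 2, 3, 5, 6, 7, 8, 14, 15).

Steps most likely to fail:

Step 7 (proposed new method). What may go wrong: ionisation of the acylal on the wrong side (loss of the aryloxide instead of pivalate), capture of the oxocarbenium ion by ring E of a second molecule, or acid-driven oligomerisation of the chromene once it has formed. The fallback uses a known ring synthesis, the intramolecular Wittig chromene synthesis; it sets out from phosphonium salt 4 and comes back at chromene 11. Commercial 1-(3-hydroxy-5-methoxyphenyl)ethanone would be silylated (i-Pr3SiCl, imidazole, DMF) to silyl ketone F1 and brominated at the methyl group (CuBr2, EtOAc/CHCl3, reflux) to phenacyl bromide F2. The phenol of 4 would be alkylated by F2 (K2CO3, acetone) to keto phosphonium salt F3. LiN(SiMe3)2 in THF should then turn F3 into the ylide, which closes onto the ketone to give 11.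

Step 14. What may go wrong: alkylation at the wrong position of ring E (para to methoxy, or between the two oxygens), self-alkylation of the opened electrophile, or proton loss from the cation to an isoflav-3-ene, which would erode the C3' configuration. The fallback replaces steric steering by positional blocking with bromine; it sets out from 12 and comes back at target 24. Desilylation of 12 (Bu4NF, AcOH, THF) should give phenol F4. NBS (2 equiv) with catalytic i-Pr2NH in CH2Cl2 should brominate both positions ortho to the free hydroxyl to give dibromophenol F5, leaving only the position para to the hydroxyl open. BF3·OEt2-mediated coupling with 22 should then give dibromo dimer F6. Hydrogenolysis of both C–Br bonds (H2, Pd/C, Et3N, EtOAc) should give bis-sulfonate F7, and KOH as in step 15 should give 24.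

Step 15. What may go wrong: oxidative degradation of the electron-rich phenols in hot alkali, or incomplete cleavage of the hindered aryl silyl ether. The fallback is a two-stage, non-hydrolytic unmasking; it sets out from 23 and comes back at 24. Mg turnings in MeOH at rt should cleave both sulfonates by electron transfer to give silyl ether triol F8. Bu4NF/AcOH in THF should then remove the silyl group to give 24.

## Further compounds

F1 | step 7 | 1-{3-methoxy-5-[(triisopropylsilyl)oxy]phenyl}ethanone | CC(=O)c1cc(OC)cc(O[Si](C(C)C)(C(C)C)C(C)C)c1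
F2 | step 7 | 2-bromo-1-{3-methoxy-5-[(triisopropylsilyl)oxy]phenyl}ethanone | BrCC(=O)c1cc(OC)cc(O[Si](C(C)C)(C(C)C)C(C)C)c1
F3 | step 7 | {[2-(2-{3-methoxy-5-[(triisopropylsilyl)oxy]phenyl}-2-oxoethoxy)-4-(tosyloxy)phenyl]methyl}triphenylphosphonium bromide | [Br-].Cc1ccc(cc1)S(=O)(=O)Oc1ccc(C[P+](c2ccccc2)(c2ccccc2)c2ccccc2)c(OCC(=O)c2cc(OC)cc(O[Si](C(C)C)(C(C)C)C(C)C)c2)c1
F4 | step 14 | (3R)-3-(3-hydroxy-5-methoxyphenyl)-3,4-dihydro-2H-chromen-7-yl 4-methylbenzenesulfonate | COc1cc(O)cc(c1)[C@@H]1COc2cc(OS(=O)(=O)c3ccc(C)cc3)ccc2C1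
F5 | step 14 | (3R)-3-(2,4-dibromo-3-hydroxy-5-methoxyphenyl)-3,4-dihydro-2H-chromen-7-yl 4-methylbenzenesulfonate | COc1cc(c(Br)c(O)c1Br)[C@@H]1COc2cc(OS(=O)(=O)c3ccc(C)cc3)ccc2C1
F6 | step 14 | (3R,4S)-4-{3,5-dibromo-4-hydroxy-2-methoxy-6-[(3R)-7-(tosyloxy)-3,4-dihydro-2H-chromen-3-yl]phenyl}-3-(2-hydroxy-4,5-dimethoxyphenyl)-3,4-dihydro-2H-chromen-7-yl 4-methylbenzenesulfonate | COc1cc(O)c([C@@H]2COc3cc(OS(=O)(=O)c4ccc(C)cc4)ccc3[C@H]2c2c(OC)c(Br)c(O)c(Br)c2[C@@H]2COc3cc(OS(=O)(=O)c4ccc(C)cc4)ccc3C2)cc1OC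
F7 | step 14 | (3R,4S)-4-{4-hydroxy-2-methoxy-6-[(3R)-7-(tosyloxy)-3,4-dihydro-2H-chromen-3-yl]phenyl}-3-(2-hydroxy-4,5-dimethoxyphenyl)-3,4-dihydro-2H-chromen-7-yl 4-methylbenzenesulfonate | COc1cc(O)c([C@@H]2COc3cc(OS(=O)(=O)c4ccc(C)cc4)ccc3[C@H]2c2c(OC)cc(O)cc2[C@@H]2COc3cc(OS(=O)(=O)c4ccc(C)cc4)ccc3C2)cc1OC
F8 | step 15 | (3R,4S)-4-{2-[(3R)-7-hydroxy-3,4-dihydro-2H-chromen-3-yl]-6-methoxy-4-[(triisopropylsilyl)oxy]phenyl}-3-(2-hydroxy-4,5-dimethoxyphenyl)-3,4-dihydro-2H-chromen-7-ol | COc1cc(O)c([C@@H]2COc3cc(O)ccc3[C@H]2c2c(OC)cc(O[Si](C(C)C)(C(C)C)C(C)C)cc2[C@@H]2COc3cc(O)ccc3C2)cc1OC
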